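The route rests on the C9–C9a bond of cyclopentane ring C. C9a is the aza-quaternary carbon shared by pyrrolidine ring A, azepane ring B and ring C. Its neighbour C12 carries lactone ring D, so ring C is read as a 2-aminocyclopentanone and carried as a cyclobutanol. The precursor is a monocyclic 1-alkynylcyclobutanol whose alkyne ends in an L-propargylglycinol sulfonamide. In one operation the sulfonamide adds to the alkyne (ring A), the enesulfonamide is protonated, and C9 shifts from carbinol carbon C12 to the iminium carbon. The four-membered ring becomes ring C, C9a is set, and the C12 ketone remains as the handle for ring D.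

Key step: step 7

Labels:
- Ring A: N4–C3–C2–C1–C9a.
- Ring B: N4–C5–C6–C7–C8–C9–C9a.
- Ring C: C9a–C9–C10–C11–C12.
- Ring D (lactone): C11–O–C14(=O)–C13–C12.
- Ring E (lactone on C3): C18–C19–C20–C21(=O)–O.
- The ethyl group sits on C10.
- SES = 2-(trimethylsilyl)ethylsulfonyl; TBDPS = tert-butyldiphenylsilyl.

The auxiliary is taken as whichever enantiomer induces the (3S)-ethyl centre of ketone 7. Both enantiomers of the amine are equally available.

**Step 1**
Reactants: 1 6-chlorohexanoyl chloride; 2 trans-2,5-dimethylpyrrolidine (enantiomer matched to the required C10 configuration)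
Product: 3 6-chloro-1-(trans-2,5-dimethylpyrrolidin-1-yl)hexan-1-one
Conditions: Et3N, CH2Cl2, 0 °C
Reagents that add atoms: none
Why: N-acylation of a secondary amine by an acid chloride is fast at 0 °C and leaves the primary alkyl chloride untouched; the two auxiliary stereocentres come from 2.

**Step 2**
Reactants: 3 6-chloro-1-(trans-2,5-dimethylpyrrolidin-1-yl)hexan-1-one; 4 but-1-ene
Product: 7 (2R,3S)-2-(4-chlorobutyl)-3-ethylcyclobutan-1-one, via keteniminium triflate 5 (not isolated), via cyclobutaniminium triflate 6 (not isolated)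
Conditions: Tf2O, 2,4,6-collidine, 4 (excess), CH2Cl2, sealed vessel, −20 to 40 °C; then H2O, 40 °C; basic Al2O3
Reagents that add atoms: water, O
Why: Keteniminium–olefin [2+2] cycloaddition: the CH2 terminus of 4 bonds to the electrophilic central carbon (future C12) so that the ethyl-bearing C10 ends next to C9, the C2-symmetric auxiliary differentiates the two faces and thereby sets C10, and hydrolysis followed by base-mediated epimerisation of the enolisable C9 should deliver the more stable trans ketone.

**Step 3**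
Reactants: 8 methyl (2S)-2-aminopent-4-ynoate hydrochloride (L-propargylglycine methyl ester hydrochloride)
Product: 9 methyl (2S)-2-(SES-amino)pent-4-ynoate
Conditions: SESCl, Et3N, CH2Cl2, 0 °C to rt
Reagents that add atoms: 2-(trimethylsilyl)ethanesulfonyl chloride (SESCl), C[Si](C)(C)CCS(=O)(=O)Cl
Why: Sulfonylation of the free-based amino ester gives an acidic, non-basic N–H that serves as the nucleophile of the key step and is later cleaved by fluoride; C3 is taken unchanged from L-propargylglycine.

**Step 4**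
Reactants: 9 methyl (2S)-2-(SES-amino)pent-4-ynoate
Product: 10 N-[(2S)-1-hydroxypent-4-yn-2-yl]-2-(trimethylsilyl)ethanesulfonamide
Conditions: LiBH4, THF, 0 °C to rt
Reagents that add atoms: none
Why: Hydride reduction of the ester with LiBH4 is chemoselective over the terminal alkyne and the sulfonamide, and C3 is not epimerised because the sulfonamide N–H is deprotonated first.

**Step 5**
Reactants: 10 N-[(2S)-1-hydroxypent-4-yn-2-yl]-2-(trimethylsilyl)ethanesulfonamide
Product: 11 N-[(2S)-1-(TBDPS-oxy)pent-4-yn-2-yl]-2-(trimethylsilyl)ethanesulfonamide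
Conditions: TBDPSCl, imidazole, DMF, rt
Reagents that add atoms: tert-butyl(chloro)diphenylsilane (TBDPSCl), CC(C)(C)[Si](Cl)(c1ccccc1)c1ccccc1
Why: Standard silylation blocks the primary oxygen, which would otherwise add 5-exo-dig to the activated alkyne in step 7, with a group that survives n-BuLi and anhydrous acid.

**Step 6**
Reactants: 11 N-[(2S)-1-(TBDPS-oxy)pent-4-yn-2-yl]-2-(trimethylsilyl)ethanesulfonamide; 7 (2R,3S)-2-(4-chlorobutyl)-3-ethylcyclobutan-1-one
Product: 13 (1R,2R,3S)-2-(4-chlorobutyl)-3-ethyl-1-[(4S)-5-(TBDPS-oxy)-4-(SES-amino)pent-1-yn-1-yl]cyclobutan-1-ol (OH trans to the chlorobutyl chain and cis to ethyl), via dilithio acetylide 12 (not isolated)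
Conditions: n-BuLi (2.1 equiv), THF, −78 °C; then 7, −78 °C; H2O quench
Reagents that add atoms: none
Why: 1,2-Addition of a lithium acetylide to a ketone: double deprotonation (N–H, then C≡C–H) gives 12, cyclobutanones add acetylides faster than they enolise, and the slim nucleophile is expected to enter pseudoaxially, anti to the cross-ring C10 ethyl group (the 1,3-effect that governs additions to 3-substituted cyclobutanones), so that the new C12 hydroxyl is trans to the C9 chain; the C12 epimer is removed by chromatography.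

**Step 7**
Reactants: 13 (1R,2R,3S)-2-(4-chlorobutyl)-3-ethyl-1-[(4S)-5-(TBDPS-oxy)-4-(SES-amino)pent-1-yn-1-yl]cyclobutan-1-ol
Product: 16 (2S,5S,8S,9R)-9-(4-chlorobutyl)-8-ethyl-1-SES-2-(TBDPS-oxymethyl)-1-azaspiro[4.4]nonan-6-one, via enesulfonamide 14 (not isolated), via N-sulfonyliminium ion 15 (not isolated)
Conditions: AgOTf (10 mol %), 4 Å MS, CH2Cl2, rt; then (+)-camphorsulfonic acid (20 mol %), 0 °C to rt
Reagents that add atoms: none
Why: AgOTf (monovalent silver) activates the C1≡C9a alkyne, the sulfonamide N–H adds to C9a (ring A, 5-endo-dig) and protodemetalation gives 14; the acid then protonates C1 to give 15, whose strained C12–C9 bond migrates to the iminium carbon while the carbinol oxygen becomes the C12 ketone (ring C, four- to five-membered by a 1,2-alkyl shift driven by release of cyclobutane strain). The closest known reaction types are the tandem hydroamination/semipinacol rearrangement of 1-(4-sulfonamidobut-1-ynyl)cyclobutanols and the acid-promoted semipinacol expansion of 2-(1-hydroxycyclobutyl) enesulfonamides to 1-azaspiro[4.4]nonan-6-ones. The one new stereocentre, C9a, is controlled by C3: allylic 1,3-strain with the sulfonyl group turns the CH2OTBDPS arm pseudoaxial, so the migrating carbon enters from the opposite face, and since C9 migrates with retention, N4 ends trans and C1 cis to the C8 chain. The step needs C9 rather than C11 to migrate, which the higher migratory aptitude of the more substituted carbon secures, and in 13 the rotamer that keeps the small OH next to the sulfonyl group places exactly C9 on the open face, so that the three elements reinforce each other. It also needs N–H addition to outrun an alkyl shift onto the metal-bound alkyne and Meyer–Schuster isomerisation, which is why a silver salt rather than a more carbophilic gold catalyst is used and the acid is added only after the alkyne is consumed. C12 ceases to be a stereocentre, and C3, C9 and C10 are not touched.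

**Step 8**
Reactants: 16 (2S,5S,8S,9R)-9-(4-chlorobutyl)-8-ethyl-1-SES-2-(TBDPS-oxymethyl)-1-azaspiro[4.4]nonan-6-one
Product: 18 (2S,5S,7S,8R,9R)-9-(4-chlorobutyl)-8-ethyl-7-hydroxy-1-SES-2-(TBDPS-oxymethyl)-1-azaspiro[4.4]nonan-6-one, via potassium enolate 17 (not isolated)
Conditions: KN(SiMe3)2, THF, −78 °C; 3-phenyl-2-(phenylsulfonyl)oxaziridine, −78 °C; AcOH
Reagents that add atoms: 3-phenyl-2-(phenylsulfonyl)oxaziridine, O=S(=O)(N1OC1c1ccccc1)c1ccccc1
Why: Davis oxidation of a ketone enolate: C11 is the only enolisable position because C9a is quaternary, and the oxaziridine approaches from the face opposite to the C10 ethyl group and the N-sulfonyl group, which sets the C11 oxygen trans to ethyl.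

**Step 9**
Reactants: 18 (2S,5S,7S,8R,9R)-9-(4-chlorobutyl)-8-ethyl-7-hydroxy-1-SES-2-(TBDPS-oxymethyl)-1-azaspiro[4.4]nonan-6-one
Product: 19 C11 2-(diethoxyphosphoryl)propanoate of 18 (both configurations at the phosphonate carbon)
Conditions: 2-(diethoxyphosphoryl)propanoic acid, DCC, DMAP (cat.), CH2Cl2, 0 °C to rt
Reagents that add atoms: 2-(diethoxyphosphoryl)propanoic acid, CCOP(=O)(OCC)C(C)C(=O)O
Why: Steglich esterification of the secondary α-ketol under neutral conditions installs C13, C14 and the C13 methyl group without epimerising C11.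

**Step 10**
Reactants: 19 C11 2-(diethoxyphosphoryl)propanoate of 18
Product: 20 (3S,9R,9aS,10R,11S)-butenolide of rings A/C/D: α-methylbutenolide C12=C13 fused to ring C at C11–C12, N4-SES, C3 CH2OTBDPS, C9 4-chlorobutyl
Conditions: LiCl, DBU, MeCN, rt to 50 °C
Reagents that add atoms: none
Why: Intramolecular Horner–Wadsworth–Emmons olefination under Masamune–Roush conditions closes ring D on the hindered C12 ketone because the phosphonate is held next to it, and the mild base leaves the alkyl chloride and C11 intact.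

**Step 11**
Reactants: 20 (3S,9R,9aS,10R,11S)-butenolide of rings A/C/D
Product: 22 (3S,9R,9aS,10R,11S,12R,13S)-α-hydroxy-α-methyl lactone of rings A/C/D (H12 cis to H11; C13 OH cis to H12), via tertiary hydroperoxide 21 (not isolated)
Conditions: Mn(dpm)3 (10 mol %), PhSiH3, O2 (1 atm), i-PrOH/CH2Cl2, 0 °C to rt; then P(OEt)3
Reagents that add atoms: dioxygen, O=O
Why: Mukaiyama-type reductive α-hydroxylation of an α,β-unsaturated lactone: a manganese hydride transfers a hydrogen atom to the β-carbon C12, where only the cis ring fusion (H12 syn to H11) is attainable, the tertiary C13 radical captures O2 on the convex face of the bicyclo[3.3.0] unit (OH cis to H12, methyl endo), and P(OEt)3 reduces hydroperoxide 21.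

**Step 12**
Reactants: 22 (3S,9R,9aS,10R,11S,12R,13S)-α-hydroxy-α-methyl lactone of rings A/C/D
Product: 24 tetracyclic amino alcohol of rings A–D with CH2OH on C3 (configuration of the target at C3, C9, C9a, C10, C11, C12, C13), via amino chloride 23 (not isolated)
Conditions: Bu4NF (4 equiv), MeCN, 60 °C; then NaI (cat.), 80 °C; work-up at pH 5
Reagents that add atoms: none
Why: Fluoride attacks both silicon atoms, so the SES group fragments (β-elimination with loss of ethylene and SO2), the TBDPS ether is cleaved, and the liberated secondary amine closes ring B by 7-exo-tet intramolecular N-alkylation under iodide catalysis without creating or touching a stereocentre.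

**Step 13**
Reactants: 24 tetracyclic amino alcohol of rings A–D
Product: 25 tetracyclic C3 carbaldehyde (C18 aldehyde, 3S)
Conditions: Dess–Martin periodinane, CH2Cl2, 0 °C to rt
Reagents that add atoms: none
Why: Dess–Martin oxidation converts the only oxidisable alcohol (the C13 hydroxyl is tertiary) into the aldehyde, the acetic acid released keeps N4 protonated, and the configurationally sensitive α-amino aldehyde is used crude so that C3 is kept.

**Step 14**
Reactants: 25 tetracyclic C3 carbaldehyde
Product: 27 pentacyclic α-methylene-γ-butyrolactone (ring E with exocyclic C20=CH2, 18S), via hydroxy ester 26 (not isolated)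
Conditions: Zn dust, ethyl 2-(bromomethyl)acrylate, THF, 50 °C
Reagents that add atoms: ethyl 2-(bromomethyl)acrylate, CCOC(=O)C(=C)CBr
Why: Barbier-type addition of the 2-(ethoxycarbonyl)allylzinc reagent to the aldehyde followed by lactonisation of the zinc alkoxide is a known entry to α-methylene-γ-butyrolactones, and zinc chelated between N4 and the aldehyde oxygen (Cram chelate) exposes the face flanked by H3, which sets the C18 oxygen syn to N4.

**Step 15**
Reactants: 27 pentacyclic α-methylene-γ-butyrolactone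
Product: 28 target CNP0260919.2
Conditions: H2 (1 atm), Pd/C, EtOAc, rt
Reagents that add atoms: none
Why: Heterogeneous hydrogenation of the exocyclic alkene from the lactone face opposite to the bulky C18 substituent places the C20 methyl cis to that substituent.

**Compound list**

1 | 6-chlorohexanoyl chloride | O=C(Cl)CCCCCCl | starting material
2 | trans-2,5-dimethylpyrrolidine (one enantiomer; the auxiliary is drawn without stereodescriptors throughout) | CC1CCC(C)N1 | starting material
3 | 6-chloro-1-(trans-2,5-dimethylpyrrolidin-1-yl)hexan-1-one | O=C(CCCCCCl)N1C(C)CCC1C | intermediate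
4 | but-1-ene | C=CCC | starting material
5 | keteniminium triflate | ClCCCCC=C=[N+]1C(C)CCC1C.[O-]S(=O)(=O)C(F)(F)F | intermediate
6 | cyclobutaniminium triflate (C9 epimers) | CC[C@H]1CC(=[N+]2C(C)CCC2C)C1CCCCCl.[O-]S(=O)(=O)C(F)(F)F | intermediate
7 | (2R,3S)-2-(4-chlorobutyl)-3-ethylcyclobutan-1-one | CC[C@H]1CC(=O)[C@@H]1CCCCCl | intermediate
8 | methyl (2S)-2-aminopent-4-ynoate hydrochloride | C#CC[C@H](N)C(=O)OC.Cl | starting material
9 | methyl (2S)-2-(SES-amino)pent-4-ynoate | C#CC[C@H](NS(=O)(=O)CC[Si](C)(C)C)C(=O)OC | intermediate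
10 | N-[(2S)-1-hydroxypent-4-yn-2-yl]-2-(trimethylsilyl)ethanesulfonamide | C#CC[C@H](NS(=O)(=O)CC[Si](C)(C)C)CO | intermediate
11 | N-[(2S)-1-(TBDPS-oxy)pent-4-yn-2-yl]-2-(trimethylsilyl)ethanesulfonamide | C#CC[C@H](NS(=O)(=O)CC[Si](C)(C)C)CO[Si](c1ccccc1)(c1ccccc1)C(C)(C)C | intermediate
12 | N,C-dilithio derivative of 11 | [Li]C#CC[C@H](N([Li])S(=O)(=O)CC[Si](C)(C)C)CO[Si](c1ccccc1)(c1ccccc1)C(C)(C)C | intermediate
13 | alkynylcyclobutanol (1R,2R,3S; side chain 4S) | CC[C@H]1C[C@](O)(C#CC[C@H](NS(=O)(=O)CC[Si](C)(C)C)CO[Si](c2ccccc2)(c2ccccc2)C(C)(C)C)[C@@H]1CCCCCl | intermediate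
14 | 2-(1-hydroxycyclobutyl) enesulfonamide (2,3-dihydropyrrole) | CC[C@H]1C[C@](O)(C2=CC[C@@H](CO[Si](c3ccccc3)(c3ccccc3)C(C)(C)C)N2S(=O)(=O)CC[Si](C)(C)C)[C@@H]1CCCCCl | intermediate
15 | N-sulfonyliminium ion (cation shown) | CC[C@H]1C[C@](O)(C2=[N+](S(=O)(=O)CC[Si](C)(C)C)[C@H](CO[Si](c3ccccc3)(c3ccccc3)C(C)(C)C)CC2)[C@@H]1CCCCCl | intermediate
16 | (2S,5S,8S,9R)-spiroketone | CC[C@H]1CC(=O)[C@]2(CC[C@@H](CO[Si](c3ccccc3)(c3ccccc3)C(C)(C)C)N2S(=O)(=O)CC[Si](C)(C)C)[C@@H]1CCCCCl | intermediate
17 | potassium enolate of 16 | CC[C@H]1C=C([O-])[C@]2(CC[C@@H](CO[Si](c3ccccc3)(c3ccccc3)C(C)(C)C)N2S(=O)(=O)CC[Si](C)(C)C)[C@@H]1CCCCCl.[K+] | intermediate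
18 | (2S,5S,7S,8R,9R)-α-hydroxy ketone | CC[C@H]1[C@H](O)C(=O)[C@]2(CC[C@@H](CO[Si](c3ccccc3)(c3ccccc3)C(C)(C)C)N2S(=O)(=O)CC[Si](C)(C)C)[C@@H]1CCCCCl | intermediate
19 | C11 2-(diethoxyphosphoryl)propanoate | CC[C@H]1[C@H](OC(=O)C(C)P(=O)(OCC)OCC)C(=O)[C@]2(CC[C@@H](CO[Si](c3ccccc3)(c3ccccc3)C(C)(C)C)N2S(=O)(=O)CC[Si](C)(C)C)[C@@H]1CCCCCl | intermediate
20 | butenolide of rings A/C/D | CC[C@H]1[C@@H]2OC(=O)C(C)=C2[C@]3(CC[C@@H](CO[Si](c4ccccc4)(c4ccccc4)C(C)(C)C)N3S(=O)(=O)CC[Si](C)(C)C)[C@@H]1CCCCCl | intermediate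
21 | C13 hydroperoxide | CC[C@H]1[C@@H]2OC(=O)[C@@](C)(OO)[C@@H]2[C@]3(CC[C@@H](CO[Si](c4ccccc4)(c4ccccc4)C(C)(C)C)N3S(=O)(=O)CC[Si](C)(C)C)[C@@H]1CCCCCl | intermediate
22 | α-hydroxy-α-methyl lactone of rings A/C/D | CC[C@H]1[C@@H]2OC(=O)[C@@](C)(O)[C@@H]2[C@]3(CC[C@@H](CO[Si](c4ccccc4)(c4ccccc4)C(C)(C)C)N3S(=O)(=O)CC[Si](C)(C)C)[C@@H]1CCCCCl | intermediate
23 | deprotected secondary amine with chlorobutyl chain | CC[C@H]1[C@@H]2OC(=O)[C@@](C)(O)[C@@H]2[C@]3(CC[C@@H](CO)N3)[C@@H]1CCCCCl | intermediate
24 | tetracyclic amino alcohol | CC[C@H]1[C@@H]2OC(=O)[C@@](C)(O)[C@@H]2[C@@]23CC[C@@H](CO)N2CCCC[C@H]13 | intermediate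
25 | tetracyclic amino aldehyde | CC[C@H]1[C@@H]2OC(=O)[C@@](C)(O)[C@@H]2[C@@]23CC[C@@H](C=O)N2CCCC[C@H]13 | intermediate
26 | (18S)-γ-hydroxy-α-methylene ester (formed as zinc alkoxide) | CC[C@H]1[C@@H]2OC(=O)[C@@](C)(O)[C@@H]2[C@@]23CC[C@@H]([C@@H](O)CC(=C)C(=O)OCC)N2CCCC[C@H]13 | intermediate
27 | α-methylene lactone | CC[C@H]1[C@@H]2OC(=O)[C@@](C)(O)[C@@H]2[C@@]23CC[C@@H]([C@@H]4CC(=C)C(=O)O4)N2CCCC[C@H]13 | intermediate
28 | CNP0260919.2 | CC[C@H]1[C@@H]2OC(=O)[C@@](C)(O)[C@@H]2[C@@]23CC[C@@H]([C@@H]4C[C@H](C)C(=O)O4)N2CCCC[C@H]13 | target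

Total step count: 15. Longest linear sequence: 13 (steps 3–15, from 8).

**Steps most likely to fail**

**Step 7.**
- What may go wrong: the metal-bound alkyne may undergo an alkyl shift or Meyer–Schuster isomerisation before the N–H adds. The 1,2-shift may also discriminate poorly between C9 and C11 or between the two iminium faces.

**Step 11.**
- What may go wrong: hydrogen atom transfer to the fully substituted, neopentyl C12 may be too slow, so that unproductive silane consumption or plain reduction takes over.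
- Fallback (sets out from 20, comes back at 22): conjugate reduction with NiCl2·6H2O/NaBH4 in MeOH gives saturated cis-fused lactone F1. At this stage it is the only lactone in the molecule. Its potassium enolate (KN(SiMe3)2, −78 °C) is hydroxylated with 3-phenyl-2-(phenylsulfonyl)oxaziridine on the convex face.

**Step 12.**
- What may go wrong: N-alkylation by the very hindered amine may lag behind chloride–fluoride exchange or base-induced lactone opening.
- Fallback (sets out from 22, comes back at 24, closes ring B by reductive amination): Finkelstein exchange (NaI, acetone) gives primary iodide F2. Oxidation with Me3NO in DMSO gives C5 aldehyde F3. Bu4NF then removes both silicon groups, and the free amine condenses with the aldehyde to cyclic iminium ion F4. NaBH(OAc)3 reduces F4 to 24.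

**Further compounds**
F1 | step 11 | saturated cis-fused α-methyl lactone (C13 epimers) | CC[C@H]1[C@@H]2OC(=O)C(C)[C@@H]2[C@]3(CC[C@@H](CO[Si](c4ccccc4)(c4ccccc4)C(C)(C)C)N3S(=O)(=O)CC[Si](C)(C)C)[C@@H]1CCCCCl
F2 | step 12 | primary iodide | CC[C@H]1[C@@H]2OC(=O)[C@@](C)(O)[C@@H]2[C@]3(CC[C@@H](CO[Si](c4ccccc4)(c4ccccc4)C(C)(C)C)N3S(=O)(=O)CC[Si](C)(C)C)[C@@H]1CCCCI
F3 | step 12 | C5 aldehyde | CC[C@H]1[C@@H]2OC(=O)[C@@](C)(O)[C@@H]2[C@]3(CC[C@@H](CO[Si](c4ccccc4)(c4ccccc4)C(C)(C)C)N3S(=O)(=O)CC[Si](C)(C)C)[C@@H]1CCCC=O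
F4 | step 12 | cyclic iminium ion (cation shown) | CC[C@H]1[C@@H]2OC(=O)[C@@](C)(O)[C@@H]2[C@@]23CC[C@@H](CO)[N+]2=CCCC[C@H]13
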